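Numbering used throughout: ring A is C1 (CH3), C2 (OH), C3 (acyl), C4 (OH), C5 (bonded to C7), C6 (OH); C7 is the methine; ring B is C1′ (bonded to C7) to C6′. Compound numbers 1–17 are those of the steps and of the list that follows them.

## Analysis of the target

The target 17 (C31H38O7) consists of two six-membered carbocycles joined through one sp3 carbon. Ring A is a benzene ring with no hydrogen left on it: methyl at C1, hydroxyl at C2, C4 and C6, a 3-phenylpropanoyl ketone at C3, and C7 at C5. Ring B is the enol form of 2,2,4,4-tetramethylcyclohexane-1,3,5-trione, bonded through C1′. The methine C7 carries ring A, ring B, a 2-methylpropyl chain and hydrogen and is the only stereocentre (S); nothing else in the molecule can relay chirality to it, so a catalyst has to set it. C7 is also the weak point: it lies between a phloroglucinol and a vinylogous acid, so base can expel the ring B enolate (retro-Michael cleavage through an ortho-quinone methide) and acid can ionise the C5–C7 bond, and either event erases the configuration. Under acid the C4 or C6 hydroxyl can in addition condense with C2′ to a pyran. The difficulty is therefore a crowded, fully substituted ring A whose three hydroxyls differ only by their neighbours, next to a configurationally fragile centre. The plan rests on the oxygen pattern of ring A: C4, C5, C6 and C1 have the polarity of a β-keto ester (ester carbon, α-carbon, ketone carbon, γ-carbon), and C2–C3 that of an alkoxyalkyne bearing an acyl group, so the ring can be assembled from these two pieces with the acyl group and every oxygen already in place.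

## Retrosynthetic reasoning

**17 back to 16.** The O–ethyl bond at C2 and the O–methyl bond at C2′ are cut. These are the two alkyl groups that the building blocks bring with them: the ethyl group belongs to the ynol ether, and the methyl group keeps ring B inert. The forward step has to remove both without acid or base acting on C7 for long; a Lewis acid with iodide at low temperature attacks only the two unhindered alkyl carbons.

**16 back to 9 and 14.** Ring A is cut at C1–C2 and C3–C4. These are the only two ring bonds whose cleavage leaves one piece as a β-keto ester derivative (C4, C5, C6, C1, in diene 9) and the other as an acyl alkyne (C2, C3, in ynone 14), each reacting with its natural polarity. Any other pair of cuts would separate the ketone from its ring carbon or call for reversed polarity. The gain is that all six substituents arrive with the ring and no electrophilic substitution has to be done on a ring that hangs on C7. The forward reaction must join the methyl-bearing diene terminus to the ethoxy carbon, close the ring at the ketene acetal carbon, and aromatise by loss of the ester alkoxy group.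

**14 back to 12 and 11, and 11 back to 10.** The bond between the alkyne and the ketone carbon is cut. The acetylide 13 from alkyne 12 is acylated once by the N-methoxy-N-methylamide 11, which comes from acid chloride 10. This keeps the sensitive ynol ether out of all but one step.

**9 back to 8 and 7.** Only O–Si bonds are cut. Keto ester 7 is a stable compound that can be purified, and two successive enolisations (first at the α-carbon to give 8, then at the γ-carbon) turn it into the diene. The forward steps must enolise only toward C1 and the ester; ring B has no enolisable hydrogen and the C7 hydrogen is not acidified.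

**7 back to 6, and 6 back to 4 and 5.** The O–methyl bond on ring B is cut first, then the bond from C7 to the α-carbon of the keto ester (the future C5–C7 bond). The forward reaction is a conjugate addition of keto ester 5 to the symmetrical acceptor 4, in which a chiral catalyst chooses the face of C7; this is the one place where the stereocentre is made. Methylation of the enol in adduct 6 follows in the same flask, because the methyl ether can no longer leave by retro-addition.

**4 back to 1 and 2.** The C7=C1′ double bond is cut. Condensation of trione 1 with aldehyde 2 through the Mannich base 3 gives the acceptor.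

## Alternatives that were turned down

**Alternative 1:** The three methyl groups on C3′ and C5′ of ring B are removed, which turns ring B into a second copy of ring A without its ketone and makes C7 non-stereogenic. The precursor is the achiral bis-phenol A1. In the forward key step one of its two enantiotopic rings is C-methylated three times by iodomethane A2 under aqueous alkali hydroxide with a chiral quaternary ammonium phase-transfer catalyst. That ring is dearomatised to the trione enol and A3, the target without its acyl group, results.
- For: it is the shortest plan by far. A1 comes from aldehyde 2 in one condensation, and the stereocentre arises from a hidden symmetry with no chiral building block. On step count it is clearly stronger than the chosen route.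
- Against: the catalyst must tell apart two rings that differ only in their position relative to C7. It must also keep three alkylations on carbon and on the same ring, while O-methylation, methylation of the second ring and methylation of the free ring A position all compete. A3 is formed as a free ring B enolate next to a phenoxide in aqueous base, which are the conditions for retro-Michael scrambling of C7. The ketone must then be put on the last free ring carbon with acid chloride 10 and a Lewis acid, the conditions that ionise C7.
- Comparison: the chosen route needs about twice as many steps. In return each carbon–carbon bond, the stereocentre and the ketone are installed in separate events, and C7 never sits between a free enolate and a phenoxide.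

**Alternative 2:** The cuts are at C8–C9 and C7–C1′, giving three pieces: the ring A styrene A4, 2-iodopropane A5 and the ring B bromo enol ether A6. In the forward key step a nickel bromide precatalyst with a chiral bis(oxazoline)-type ligand is reduced by zinc metal to zerovalent nickel. The isopropyl radical from A5 adds to the styrene terminus, and the benzylic radical at C7 is captured and coupled with the alkenyl group of A6 to give the tetrabenzyl ether A7.
- For: it is convergent, and C7 is set in the same event that makes two carbon–carbon bonds. The end game is a neutral hydrogenolysis of four benzyl groups, which is gentler than the dealkylation at the end of the chosen route; on that point the alternative is stronger.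
- Against: the radical at C7 sits between two ortho benzyloxy groups on a hexasubstituted ring. The bromine-bearing carbon of A6 lies between a carbonyl and an alkoxy carbon that adjoins a quaternary centre. The bond-forming reductive elimination therefore joins two very hindered carbons, and the selectivity of such couplings is built on unhindered styrenes. A4 itself needs four or five operations on a fully substituted ring.
- Comparison: the step count is similar. The chosen route places its risk in a ring closure with a strong polarity bias and sets C7 earlier on an unhindered acceptor.

**Alternative 3:** Ring A is cut at C1–C6 and C2–C3 (with C5–C6 opened and re-closed), giving the cyclobutenone A8 and 1-ethoxyprop-1-yne A9. On heating in toluene A8 opens to a vinylketene, which adds to A9 in a [2+2] sense. The new cyclobutenone opens again, a six-electron ring closure follows, and tautomerisation gives the phenol A10.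
- For: this benzannulation manifold is established and its regiochemistry is predictable. On precedent for the ring-forming event it is stronger than the chosen key step.
- Against: A10 has hydrogen at C3. The ketone must still be introduced by acylation with 10 between two ethoxy groups under a Lewis acid on the assembled, acid-sensitive skeleton, and two aryl ethyl ethers plus the enol methyl ether then have to be cleaved. A8 has to be built by a ketene cycloaddition from a C7-chiral β-branched acid, which adds steps before the key step. The temperatures needed lie close to those at which ethyl alkynyl ethers lose ethene.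
- Comparison: it is longer by two or three steps. The chosen route delivers the ketone together with the ring and runs at lower temperature, at the price of a two-carbon partner that has not been tried.

Key step: step 7

Assumption: syncarpic acid 1, ethoxyacetylene 12 (as a solution in hexanes) and the cinchona squaramide of step 2 are bought.
Remark: C7 keeps one spatial arrangement from step 2 onward; its descriptor is S in 6, 7, 16 and 17 and R in 8, 9 and 15 only because the CIP ranking of its neighbours changes.

## Route

**Step 1**
Reactants: 1 syncarpic acid (2,2,4,4-tetramethylcyclohexane-1,3,5-trione); 2 3-methylbutanal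
Product: 4 2-(3-methylbutylidene)-4,4,6,6-tetramethylcyclohexane-1,3,5-trione, via Mannich base 3 (not isolated)
Conditions: piperidine (1.05 equiv), CH2Cl2, 0 °C → rt; then 1 M HCl (aq), 0 °C; crude 4 used at once
Reagents that add atoms: none
Why: Knoevenagel condensation run through the Mannich base: the iminium ion from 2 and the amine is attacked by the acidic trione 1, and acid then expels the amine from 3 to leave the exocyclic alkene. The acceptor is symmetrical about the alkene, so no E/Z question arises.

**Step 2**
Reactants: 4 2-(3-methylbutylidene)-4,4,6,6-tetramethylcyclohexane-1,3,5-trione; 5 methyl 3-oxopentanoate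
Product: 7 methyl 2-[(1S)-1-(2-methoxy-3,3,5,5-tetramethyl-4,6-dioxocyclohex-1-en-1-yl)-3-methylbutyl]-3-oxopentanoate (both epimers at C2 of the pentanoate), via Michael adduct 6 (not isolated)
Conditions: quinine- or quinidine-derived 9-epi squaramide 3-{[3,5-bis(trifluoromethyl)phenyl]amino}-4-[(6′-methoxycinchonan-9-yl)amino]cyclobut-3-ene-1,2-dione (5 mol %, pseudo-enantiomer giving (S)-C7 in 6), toluene, −20 °C; then MeOH, Me3SiCHN2 (2 M in hexanes, 1.3 equiv), 0 °C
Reagents that add atoms: (trimethylsilyl)diazomethane, C[Si](C)(C)C=[N+]=[N-]
Why: Catalytic asymmetric Michael addition of a β-keto ester to an alkylidene 1,3-dione: the quinuclidine nitrogen deprotonates 5 while the squaramide N–H bonds hold a carbonyl of 4, so the enolate reaches one enantiotopic face of C7 and sets it (the pseudo-enantiomers give opposite faces, so the S sense is secured by the choice between the two once the sense of induction is assigned). Diazomethane released from the silyl reagent and MeOH methylates only the strongly acidic ring B enol of 6, whose two flanking oxygens are equivalent, and this blocks both retro-Michael cleavage and hemiketal closure; the centre at C2 of the pentanoate becomes trigonal in step 3 and needs no control.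

**Step 3**
Reactants: 7 methyl 2-[(1S)-1-(2-methoxy-3,3,5,5-tetramethyl-4,6-dioxocyclohex-1-en-1-yl)-3-methylbutyl]-3-oxopentanoate
Product: 8 methyl 2-[(1R)-1-(2-methoxy-3,3,5,5-tetramethyl-4,6-dioxocyclohex-1-en-1-yl)-3-methylbutyl]-3-(trimethylsilyloxy)pent-2-enoate (double-bond isomers, both usable)
Conditions: Me3SiCl (1.5 equiv), Et3N (2 equiv), toluene, rt → 40 °C; filtration under argon
Reagents that add atoms: chlorotrimethylsilane, C[Si](C)(C)Cl
Why: Soft enolisation and O-silylation of a β-keto ester with a chlorosilane and a tertiary amine, the usual first stage toward a 1,3-bis(silyl enol ether). Ring B has no enolisable hydrogen and the C7 hydrogen is not acidified; any deconjugated enol ether that forms converges on 9 in step 4.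

**Step 4**
Reactants: 8 methyl 2-[(1R)-1-(2-methoxy-3,3,5,5-tetramethyl-4,6-dioxocyclohex-1-en-1-yl)-3-methylbutyl]-3-(trimethylsilyloxy)pent-2-enoate
Product: 9 (1Z,3Z)-1-methoxy-2-[(1R)-1-(2-methoxy-3,3,5,5-tetramethyl-4,6-dioxocyclohex-1-en-1-yl)-3-methylbutyl]-1,3-bis(trimethylsilyloxy)penta-1,3-diene (ketene acetal geometry immaterial)
Conditions: LiN(i-Pr)2 (1.3 equiv), Me3SiCl (1.5 equiv, present from the start), THF, −78 → −20 °C; hexane, filtration under argon, used crude
Reagents that add atoms: chlorotrimethylsilane, C[Si](C)(C)Cl
Why: γ-Deprotonation of the β-silyloxy enoate gives the extended ester enolate, which the chlorosilane already in the flask traps on oxygen before it can attack ring B. The methyl group settles anti to the bulky substituent on the neighbouring carbon (3Z), and the C7 hydrogen is cross-conjugated and is not removed.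

**Step 5**
Reactants: 10 3-phenylpropanoyl chloride
Product: 11 N-methoxy-N-methyl-3-phenylpropanamide
Conditions: MeNH(OMe)·HCl (1.1 equiv), Et3N (2.2 equiv), CH2Cl2, 0 °C → rt
Reagents that add atoms: N,O-dimethylhydroxylamine hydrochloride, CNOC.Cl
Why: N-Acylation of the hydroxylamine by an acid chloride; the product is the acylating agent that stops cleanly at the ketone stage in step 6.

**Step 6**
Reactants: 12 ethoxyacetylene; 11 N-methoxy-N-methyl-3-phenylpropanamide
Product: 14 1-ethoxy-5-phenylpent-1-yn-3-one, via lithium ethoxyacetylide 13 (not isolated)
Conditions: 12 (1.3 equiv), n-BuLi (1.2 equiv), THF, −78 °C; then 11, −78 → −30 °C; cold pH 7 phosphate/NH4Cl quench; quick filtration through Et3N-deactivated silica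
Reagents that add atoms: none
Why: The terminal alkyne is deprotonated and the acetylide 13 adds to the amide to give a five-membered lithium chelate that collapses to the ketone only at the quench, so a second addition is excluded. A cold, neutral work-up spares the acid-sensitive ynol ether.

**Step 7**
Reactants: 9 (1Z,3Z)-1-methoxy-2-[(1R)-1-(2-methoxy-3,3,5,5-tetramethyl-4,6-dioxocyclohex-1-en-1-yl)-3-methylbutyl]-1,3-bis(trimethylsilyloxy)penta-1,3-diene; 14 1-ethoxy-5-phenylpent-1-yn-3-one
Product: 16 1-{2-ethoxy-4,6-dihydroxy-5-[(1S)-1-(2-methoxy-3,3,5,5-tetramethyl-4,6-dioxocyclohex-1-en-1-yl)-3-methylbutyl]-3-methylphenyl}-3-phenylpropan-1-one, via cycloadduct 15 (not isolated)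
Conditions: 9 (1.5 equiv), 14 (1 equiv), toluene (1 M), argon, sealed tube, 25 → 60 °C; then 0.5 M HCl, THF, 0 °C
Reagents that add atoms: none
Why: Proposed new method: diene 9 is the bis(silyl enol ether) of a β-keto ester and is most nucleophilic at its methyl-bearing terminus (future C1), while ynone 14 is a push–pull alkyne whose ethoxy carbon (future C2) is electrophilic both as the β-carbon of the ynone and as the oxygen-bearing carbon of an ynol ether, so the two polarisations agree on one orientation. The C1–C2 bond should form first, in a strongly asynchronous [4+2] cycloaddition or as a Mukaiyama–Michael addition that leaves a 2-ethoxyallenolate and an oxygen-stabilised cation on the diene part; the allenolate carbon between the two oxygen-bearing carbons (future C3) then closes on the ketene acetal carbon (future C4) in a 6-exo-trig attack on its C=O+ unit, which gives the cyclohexa-1,4-diene 15 and is the only ring closure of the step. Cold aqueous acid collapses the methyl silyl ketal at C4 to a carbonyl with loss of methanol, the dienone enolises through the C1 hydrogen to the phenol, and the silyl ether at C6 is hydrolysed, so ring A appears with the ketone between the ethoxy group and a free hydroxyl. The closest known reaction type is the cyclocondensation of 1-alkoxy-1,3-bis(silyloxy)buta-1,3-dienes with acetylenic esters and ketones to resorcinols ([4+2] with aromatisation) and with 3-alkoxy enones to salicylates (formal [3+3]); an alkoxyethynyl ketone has not been used as the two-carbon partner. No stereocentre that survives is formed (C1 and C4 of 15 become trigonal), and C7, which has neither an acidic hydrogen nor a leaving group, should pass unchanged. The step needs regioselectivity, which the matched polarity secures, and closure at C4 in place of an aldol-type closure of the diene α-carbon on the ketone; that carbon already carries the C7 substituent, so such a closure would make a quaternary centre that cannot aromatise, and no Lewis acid is present to activate the ketone. The temperature must stay well below about 100 °C, where ethyl alkynyl ethers expel ethene, and the bulky group on the internal diene carbon together with the outward methyl group (3Z) favours the s-cis conformer that the closure requires.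

**Step 8**
Reactants: 16 1-{2-ethoxy-4,6-dihydroxy-5-[(1S)-1-(2-methoxy-3,3,5,5-tetramethyl-4,6-dioxocyclohex-1-en-1-yl)-3-methylbutyl]-3-methylphenyl}-3-phenylpropan-1-one
Product: 17 1-{2,4,6-trihydroxy-3-[(1S)-1-(2-hydroxy-3,3,5,5-tetramethyl-4,6-dioxocyclohex-1-en-1-yl)-3-methylbutyl]-5-methylphenyl}-3-phenylpropan-1-one (the target)
Conditions: BCl3 (1 M in CH2Cl2, 6 equiv), n-Bu4NI (4 equiv), CH2Cl2, −78 → 0 °C; then ice-water
Reagents that add atoms: none
Why: Lewis acid–iodide dealkylation: BCl3 binds the carbonyl-activated ether oxygens and iodide attacks the unhindered ethyl and methyl carbons (SN2), a known low-temperature cleavage of primary alkyl aryl ethers and of vinylogous esters. The C2 ethyl ether is ortho to the ketone and twisted out of conjugation by its two neighbours, which marks it for cleavage; the phenols are held as borates and cannot add to C2′, and no bond to C7 is touched.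

## Compound list

1 | syncarpic acid (2,2,4,4-tetramethylcyclohexane-1,3,5-trione) | CC1(C)C(=O)CC(=O)C(C)(C)C1=O | starting material
2 | 3-methylbutanal | CC(C)CC=O | starting material
3 | 3-hydroxy-4,4,6,6-tetramethyl-2-[3-methyl-1-(piperidin-1-yl)butyl]cyclohex-2-ene-1,5-dione (Mannich base, racemic, not isolated) | CC(C)CC(N1CCCCC1)C1=C(O)C(C)(C)C(=O)C(C)(C)C1=O | intermediate
4 | 2-(3-methylbutylidene)-4,4,6,6-tetramethylcyclohexane-1,3,5-trione | CC(C)CC=C1C(=O)C(C)(C)C(=O)C(C)(C)C1=O | intermediate
5 | methyl 3-oxopentanoate | CCC(=O)CC(=O)OC | starting material
6 | methyl 2-[(1S)-1-(2-hydroxy-3,3,5,5-tetramethyl-4,6-dioxocyclohex-1-en-1-yl)-3-methylbutyl]-3-oxopentanoate (Michael adduct, not isolated) | CCC(=O)C(C(=O)OC)[C@H](CC(C)C)C1=C(O)C(C)(C)C(=O)C(C)(C)C1=O | intermediate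
7 | methyl 2-[(1S)-1-(2-methoxy-3,3,5,5-tetramethyl-4,6-dioxocyclohex-1-en-1-yl)-3-methylbutyl]-3-oxopentanoate | CCC(=O)C(C(=O)OC)[C@H](CC(C)C)C1=C(OC)C(C)(C)C(=O)C(C)(C)C1=O | intermediate
8 | methyl 2-[(1R)-1-(2-methoxy-3,3,5,5-tetramethyl-4,6-dioxocyclohex-1-en-1-yl)-3-methylbutyl]-3-(trimethylsilyloxy)pent-2-enoate | CCC(O[Si](C)(C)C)=C(C(=O)OC)[C@H](CC(C)C)C1=C(OC)C(C)(C)C(=O)C(C)(C)C1=O | intermediate
9 | (1Z,3Z)-1-methoxy-2-[(1R)-1-(2-methoxy-3,3,5,5-tetramethyl-4,6-dioxocyclohex-1-en-1-yl)-3-methylbutyl]-1,3-bis(trimethylsilyloxy)penta-1,3-diene | C/C=C(\O[Si](C)(C)C)/C(=C(/OC)O[Si](C)(C)C)[C@H](CC(C)C)C1=C(OC)C(C)(C)C(=O)C(C)(C)C1=O | intermediate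
10 | 3-phenylpropanoyl chloride | O=C(Cl)CCc1ccccc1 | starting material
11 | N-methoxy-N-methyl-3-phenylpropanamide | CON(C)C(=O)CCc1ccccc1 | intermediate
12 | ethoxyacetylene | C#COCC | starting material
13 | lithium ethoxyacetylide (not isolated) | [Li]C#COCC | intermediate
14 | 1-ethoxy-5-phenylpent-1-yn-3-one | CCOC#CC(=O)CCc1ccccc1 | intermediate
15 | 1-{2-ethoxy-6-methoxy-3-methyl-5-[(1R)-1-(2-methoxy-3,3,5,5-tetramethyl-4,6-dioxocyclohex-1-en-1-yl)-3-methylbutyl]-4,6-bis(trimethylsilyloxy)cyclohexa-1,4-dien-1-yl}-3-phenylpropan-1-one (cycloadduct, mixture at the two ring sp3 carbons, not isolated) | CC1C(OCC)=C(C(=O)CCc2ccccc2)C(OC)(O[Si](C)(C)C)C([C@H](CC(C)C)C2=C(OC)C(C)(C)C(=O)C(C)(C)C2=O)=C1O[Si](C)(C)C | intermediate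
16 | 1-{2-ethoxy-4,6-dihydroxy-5-[(1S)-1-(2-methoxy-3,3,5,5-tetramethyl-4,6-dioxocyclohex-1-en-1-yl)-3-methylbutyl]-3-methylphenyl}-3-phenylpropan-1-one | Cc1c(OCC)c(C(=O)CCc2ccccc2)c(O)c([C@H](CC(C)C)C2=C(OC)C(C)(C)C(=O)C(C)(C)C2=O)c1O | intermediate
17 | 1-{2,4,6-trihydroxy-3-[(1S)-1-(2-hydroxy-3,3,5,5-tetramethyl-4,6-dioxocyclohex-1-en-1-yl)-3-methylbutyl]-5-methylphenyl}-3-phenylpropan-1-one | Cc1c(O)c(C(=O)CCc2ccccc2)c(O)c([C@H](CC(C)C)C2=C(O)C(C)(C)C(=O)C(C)(C)C2=O)c1O | target

## Step count and risks

Total step count: 8. Longest linear sequence: 6 steps (1, 2, 3, 4, 7, 8); the ynone branch has 2 steps (5, 6).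

**Step 7 (key step, proposed new method).**
- Most likely failure: no ring formation below the temperature ceiling, because the ethoxy donor raises the acceptor level of the alkyne and a hexasubstituted ring is being closed between two crowded partners.
- Second to this: closure through the ketone carbon or its oxygen in place of C3–C4 bond formation, loss of the silyl groups from the diene by adventitious acid, and loss of ethene from the ynol ether if the mixture is heated too far.
- A catalytic amount of Me3SiOSO2CF3 at −78 °C in CH2Cl2 is the first adjustment.
- Fallback, known chemistry, setting out from 4 and 10 and rejoining the route at 17: ring A is not built but bought. Acid chloride 10 acylates 2-methylbenzene-1,3,5-triol (AlCl3, nitrobenzene/CH2Cl2) at one of its two equivalent free positions to give 1-(2,4,6-trihydroxy-3-methylphenyl)-3-phenylpropan-1-one F1. Its single remaining ring carbon then adds to acceptor 4 in a Friedel–Crafts-type Michael addition under LiAl[(R)-1,1′-binaphthalene-2,2′-diolate]2, or as the racemate followed by chromatography on a chiral phase, which gives 17 directly.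

**Step 2.**
- Most likely failure: erosion of enantiomeric purity by reversible addition before the enol is methylated, or closure of adduct 6 to a hemiketal and then a 4H-pyran, which withdraws it from methylation.
- Fallback, setting out from 4 and 5 and rejoining at 7: the addition is run with Et3N (10 mol %) in CH2Cl2 to give the racemic methyl 2-[1-(2-hydroxy-3,3,5,5-tetramethyl-4,6-dioxocyclohex-1-en-1-yl)-3-methylbutyl]-3-oxopentanoate F2. This is methylated in the flask to the racemic methyl 2-[1-(2-methoxy-3,3,5,5-tetramethyl-4,6-dioxocyclohex-1-en-1-yl)-3-methylbutyl]-3-oxopentanoate F3. Supercritical-fluid chromatography on amylose tris(3,5-dimethylphenylcarbamate) separates the stereoisomers; the two epimers of the (S)-C7 series are pooled, since their second centre is lost in step 3, and enter the route as 7.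

**Step 8.**
- Most likely failure: acid-induced ionisation at C7 (loss of configuration) or condensation of a ring A hydroxyl with C2′ to a pyran during the Lewis-acid treatment, or incomplete removal of the hindered ring B methyl group.
- Fallback, setting out from 16 and rejoining at 17, with no new isolated compound: nucleophilic dealkylation under basic conditions with NaSEt in DMF at 90–110 °C. The thiolate attacks the methyl and ethyl carbons by SN2 while the product is held as its phenoxide/enolate salt and cannot condense; the reaction time is kept short because hot base invites retro-Michael cleavage.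

**Step 4 (with step 3).**
- Most likely failure: slow enolisation of the hindered keto ester in step 3, or in step 4 attack of the amide base or of the ester enolate oxygen on ring B before silylation.
- Fallback, setting out from 7 and rejoining at 9, with no new compound: one-flask soft enolisation with Me3SiOSO2CF3 (2.5 equiv) and Et3N (3 equiv) in Et2O at 0 °C → rt. Both oxygens are silylated without a lithium amide and without isolating 8.

**Step 6.**
- Most likely failure: conjugate addition of the released N-methoxy-N-methylamine to the product when the chelate collapses, or hydration of the ynol ether during work-up and chromatography.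
- Fallback, setting out from 13 and rejoining at 14: acetylide 13 is added to 3-phenylpropanal (THF, −78 °C) to give 1-ethoxy-5-phenylpent-1-yn-3-ol F4, which is oxidised with MnO2 in CH2Cl2 at rt under neutral conditions to 14; no amine is present at any stage.

Further compounds
F1 | step 7 | 1-(2,4,6-trihydroxy-3-methylphenyl)-3-phenylpropan-1-one | Cc1c(O)cc(O)c(C(=O)CCc2ccccc2)c1O
F2 | step 2 | racemic methyl 2-[1-(2-hydroxy-3,3,5,5-tetramethyl-4,6-dioxocyclohex-1-en-1-yl)-3-methylbutyl]-3-oxopentanoate (not isolated) | CCC(=O)C(C(=O)OC)C(CC(C)C)C1=C(O)C(C)(C)C(=O)C(C)(C)C1=O
F3 | step 2 | racemic methyl 2-[1-(2-methoxy-3,3,5,5-tetramethyl-4,6-dioxocyclohex-1-en-1-yl)-3-methylbutyl]-3-oxopentanoate | CCC(=O)C(C(=O)OC)C(CC(C)C)C1=C(OC)C(C)(C)C(=O)C(C)(C)C1=O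
F0 | step 4 | none | none
F4 | step 6 | 1-ethoxy-5-phenylpent-1-yn-3-ol | CCOC#CC(O)CCc1ccccc1
F0 | step 8 | none | none
A1 | alternative 1 | 1,1-bis(2,4,6-trihydroxy-3-methylphenyl)-3-methylbutane | CC(C)CC(c1c(O)cc(O)c(C)c1O)c1c(O)cc(O)c(C)c1O
A2 | alternative 1 | iodomethane | CI
A3 | alternative 1 | 3-hydroxy-4,4,6,6-tetramethyl-2-[3-methyl-1-(2,4,6-trihydroxy-3-methylphenyl)butyl]cyclohex-2-ene-1,5-dione, C7 as in 17 | Cc1c(O)cc(O)c([C@H](CC(C)C)C2=C(O)C(C)(C)C(=O)C(C)(C)C2=O)c1O
A4 | alternative 2 | 1-[2,4,6-tris(benzyloxy)-3-ethenyl-5-methylphenyl]-3-phenylpropan-1-one | Cc1c(OCc2ccccc2)c(C(=O)CCc2ccccc2)c(OCc2ccccc2)c(C=C)c1OCc1ccccc1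
A5 | alternative 2 | 2-iodopropane | CC(C)I
A6 | alternative 2 | 3-(benzyloxy)-2-bromo-4,4,6,6-tetramethylcyclohex-2-ene-1,5-dione | O=C1C(Br)=C(OCc2ccccc2)C(C)(C)C(=O)C1(C)C
A7 | alternative 2 | tetrabenzyl ether of 17 (three ring A benzyl ethers and the ring B benzyl enol ether), C7 as in 17 | Cc1c(OCc2ccccc2)c(C(=O)CCc2ccccc2)c(OCc2ccccc2)c([C@H](CC(C)C)C2=C(OCc3ccccc3)C(C)(C)C(=O)C(C)(C)C2=O)c1OCc1ccccc1
A8 | alternative 3 | 3-ethoxy-4-[1-(2-methoxy-3,3,5,5-tetramethyl-4,6-dioxocyclohex-1-en-1-yl)-3-methylbutyl]cyclobut-2-en-1-one, C7 as in 17, ring carbon 4 unassigned | CCOC1=CC(=O)C1[C@H](CC(C)C)C1=C(OC)C(C)(C)C(=O)C(C)(C)C1=O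
A9 | alternative 3 | 1-ethoxyprop-1-yne | CCOC#CC
A10 | alternative 3 | 2-[1-(2,4-diethoxy-6-hydroxy-5-methylphenyl)-3-methylbutyl]-3-methoxy-4,4,6,6-tetramethylcyclohex-2-ene-1,5-dione, C7 as in 17 | Cc1c(OCC)cc(OCC)c([C@H](CC(C)C)C2=C(OC)C(C)(C)C(=O)C(C)(C)C2=O)c1O
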